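**Retrosynthetic overview**

1. Locants: C1 (ring carbon bearing C7H2OAc), C2 (=CH), C3 (CHOH), C4 (epoxide carbon bearing the chain C1′–C12′), C5 (epoxide CH), C6 (C=O). Target ⇐ primary acetylation and O-desilylation of an epoxy enone diol.
2. Epoxy enone ⇐ one fluoride operation on a 7-oxanorbornene silyl enol ether: C6 enolate, E1cB opening of the C2–O bridge, then the C5 alkoxide displaces an endo C4–Br. The furan oxygen ends as the epoxide oxygen (epoxide = last ring).
3. Chain: C1′–C2′ bond by addition of a C14 alkenyllithium (Negishi carboalumination of a geranyl-derived alkyne) to the exo C4 aldehyde of the cycloadduct.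
4. Key disconnection: C2–C3 and C4–C5 together, by a silicon-tethered intramolecular Diels–Alder reaction that dearomatises a 3-siloxyfuran with the Z enol silyl ether of bromomalonaldehyde. Carbocycle, temporary oxygen bridge and temporary silaketal ring all form here.
5. Enabling feature: ring C1–C6 has oxygen on adjacent C5 and C6 next to C1=C2, so C5–C6–C1–C2 with an oxygen bridging C5 and C2 is a 3-oxyfuran. The C7 hydroxymethyl on C1 lies three bonds from the C3 hydroxyl, so a C7–O–Si–O–C3 tether can deliver the dienophile only to C2 and only from the endo side.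

Key step: step 8

Assumption: the tryptophan-derived oxazaborolidinone is taken to shield the same face of the formyl-bound α-bromo enal as in its known cycloadditions of 2-bromoacrolein; on that model the catalyst from (R)-tryptophan gives the enantiomer needed (the catalyst from (S)-tryptophan would be used if the tether reverses the sense).

**Route**

Step 1
Reactants: 1 methyl 4-oxotetrahydrofuran-3-carboxylate
Product: 2 methyl 4-hydroxyfuran-3-carboxylate
Conditions: DDQ, 1,4-dioxane, 80 °C
Reagents that add atoms: none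
Why: DDQ dehydrogenation of the enolised cyclic β-keto ester (a 2,5-dihydrofuran) is driven by aromatisation to the hydroxyfuran, which the hydrogen bond to the ester holds as the enol; no stereocenter is formed.

Step 2
Reactants: 2 methyl 4-hydroxyfuran-3-carboxylate
Product: 3 methyl 4-(triisopropylsilyloxy)furan-3-carboxylate
Conditions: TIPSOTf, Et3N, CH2Cl2, 0 °C
Reagents that add atoms: triisopropylsilyl trifluoromethanesulfonate CC(C)[Si](C(C)C)(C(C)C)OS(=O)(=O)C(F)(F)F
Why: O-silylation of the enol with a silyl triflate and an amine base gives the 3-siloxyfuran, which is both the masked C6 ketone and the donor that activates the later diene.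

Step 3
Reactants: 3 methyl 4-(triisopropylsilyloxy)furan-3-carboxylate
Product: 4 [4-(triisopropylsilyloxy)furan-3-yl]methanol
Conditions: DIBAL-H (i-Bu2AlH), CH2Cl2, −78 °C; aq. potassium sodium tartrate
Reagents that add atoms: none
Why: Hydride reduction of the ester to the primary alcohol (C7) should leave the furyl silyl ether untouched at low temperature.

Step 4
Reactants: 5 geranyl bromide
Product: 6 trimethyl[(5E)-6,10-dimethylundeca-5,9-dien-1-yn-1-yl]silane
Conditions: 1-(trimethylsilyl)propyne, n-BuLi, THF, −78 → −20 °C; then 5, −78 °C → rt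
Reagents that add atoms: 1-(trimethylsilyl)propyne CC#C[Si](C)(C)C
Why: SN2 alkylation of the allylic bromide by the lithiated silylpropyne, whose silyl group suppresses allenyl coupling, should keep the E double bond.

Step 5
Reactants: 6 trimethyl[(5E)-6,10-dimethylundeca-5,9-dien-1-yn-1-yl]silane
Product: 7 (5E)-6,10-dimethylundeca-5,9-dien-1-yne
Conditions: K2CO3, MeOH, rt
Reagents that add atoms: none
Why: Base-catalysed methanolysis of the alkynyl C–Si bond (protodesilylation) frees the terminal alkyne.

Step 6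
Reactants: 7 (5E)-6,10-dimethylundeca-5,9-dien-1-yne
Product: 9 (1E,5E)-1-iodo-2,6,10-trimethylundeca-1,5,9-triene, via alkenyldimethylalane 8 (not isolated)
Conditions: AlMe3, Cp2ZrCl2 (cat.), CH2Cl2, 0 °C → rt; then I2, THF, −30 → 0 °C
Reagents that add atoms: trimethylaluminium C[Al](C)C; iodine II
Why: Negishi zirconium-catalysed carboalumination adds methyl and aluminium syn across the alkyne with aluminium at the terminus, and iodinolysis with retention should give the E trisubstituted vinyl iodide.

Step 7
Reactants: 4 [4-(triisopropylsilyloxy)furan-3-yl]methanol; 10 2-bromomalonaldehyde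
Product: 12 mixed diisopropylsilaketal of alcohol 4 and the Z enol of 10, via chlorosilane 11 (not isolated)
Conditions: i-Pr2SiCl2 (excess), Et3N, CH2Cl2, 0 °C; volatiles removed; then 10, Et3N, CH2Cl2, −40 → −20 °C; cold filtration, used crude
Reagents that add atoms: dichlorodiisopropylsilane CC(C)[Si](Cl)(Cl)C(C)C
Why: Stepwise silyl ether formation at silicon (primary alcohol first, then O-silylation of the symmetric malonaldehyde enol, for which silyl migration between the two oxygens is degenerate) should give the silaketal with the more stable Z enol ether, siloxy trans to formyl.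

Step 8
Reactants: 12 mixed diisopropylsilaketal of alcohol 4 and the Z enol of 10
Product: 13 silicon-bridged 7-oxabicyclo[2.2.1]hept-5-ene aldehyde (C4: exo-CHO and endo-Br; C3: endo-O; C6: OSi(i-Pr)3)
Conditions: (4R)-2-butyl-4-(1H-indol-3-ylmethyl)-3-(4-methylphenylsulfonyl)-1,3,2-oxazaborolidin-5-one (0.2 equiv, from N-tosyl-(R)-tryptophan and BuB(OH)2), CH2Cl2, −78 → −40 °C
Reagents that add atoms: none
Why: Proposed new method: the enal of 12, bound through its formyl oxygen to the chiral boron Lewis acid, should undergo a concerted, asynchronous [4π+2π] cycloaddition across the furan α-carbons (C3 to C2, C4 to C5) that dearomatises the furan; the closest known reactions are type 2 intramolecular Diels–Alder reactions of 2-substituted dienes through disposable silicon-acetal tethers and the oxazaborolidinone-catalysed Diels–Alder reaction of furan with 2-bromoacrolein. The six-membered carbocycle closes by suprafacial [4+2] addition, the furan ring becoming the oxygen bridge of a 7-oxabicyclo[2.2.1]heptene, and the seven-membered 1,3,2-dioxasilepane closes with the C2–C3 bond in the type 2 mode (tether anchored on the internal diene carbon C1, bridgehead C1=C6 double bond in a bicyclo[4.3.1] frame relaxed by the long Si–O bonds). The bridgeheads C2 and C5 are fixed by addition to one furan face; C3 carries its oxygen endo because only the endo C3–O bond can be spanned by the four-atom C7–O–Si–O chain; C4 then has bromine endo and formyl exo, since the Z enol ether geometry is transferred stereospecifically. The step needs regiochemistry opposite to the polar preference (the 3-siloxy group makes C5 the nucleophilic terminus and C3 is the electrophilic β-carbon of the enal), and the tether secures it because C3 can reach only C2. The absolute sense comes from the catalyst, which should shield one face of the enal as in its exo-formyl adducts of 2-bromoacrolein; the anti relation between the bridge oxygen on C5 and the endo bromide on C4 set here is what later lets the furan oxygen become the epoxide oxygen.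

Step 9
Reactants: 9 (1E,5E)-1-iodo-2,6,10-trimethylundeca-1,5,9-triene; 13 silicon-bridged 7-oxabicyclo[2.2.1]hept-5-ene aldehyde
Product: 16 C1′-(S) tert-butyldimethylsilyl ether of the alkenyl adduct, via alkenyllithium 14 (not isolated), via lithium alkoxide 15 (not isolated)
Conditions: 9, t-BuLi (2 equiv), Et2O, −78 °C; then 13, −78 °C; then TBSOTf, −78 → −30 °C
Reagents that add atoms: tert-butyldimethylsilyl trifluoromethanesulfonate CC(C)(C)[Si](C)(C)OS(=O)(=O)C(F)(F)F
Why: Iodine–lithium exchange and 1,2-addition to the α-bromo aldehyde in the Cornforth–Evans sense (C=O anti to C–Br, attack along the C5 bridgehead flank where lithium can bind the bridge oxygen) should set C1′ as S, and silylation in the cold keeps the alkoxide from displacing the neighbouring bromide.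

Step 10
Reactants: 16 C1′-(S) tert-butyldimethylsilyl ether of the alkenyl adduct
Product: 19 epoxy enone diol with C1′-OTBS, via oxanorbornanone enolate 17 (not isolated), via ring-opened C5 alkoxide 18 (not isolated)
Conditions: Bu4NF (3.3 equiv), THF, −78 → −20 °C; AcOH
Reagents that add atoms: none
Why: Fluoride cleaves the enol silyl ether to the C6 enolate, which should open the strained oxygen bridge by E1cB elimination (C1=C2 formed, oxygen kept on C5); the C5 alkoxide, held anti to the endo bromide, then closes the epoxide by intramolecular SN2 with inversion at C4, while the silaketal is cleaved to the C3 and C7 hydroxyls.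

Step 11
Reactants: 19 epoxy enone diol with C1′-OTBS
Product: 20 C7 acetate of 19
Conditions: AcCl, 2,4,6-collidine, CH2Cl2, −78 °C
Reagents that add atoms: acetyl chloride CC(=O)Cl
Why: Acylation with acetyl chloride and collidine at low temperature should be selective for the primary allylic alcohol over the hindered secondary C3 hydroxyl.

Step 12
Reactants: 20 C7 acetate of 19
Product: 21 target CNP0137670.2
Conditions: HF·pyridine, pyridine, THF, 0 °C → rt
Reagents that add atoms: none
Why: Fluoride cleavage of the silyl ether under buffered, non-basic conditions avoids Payne rearrangement of the epoxy alcohols and should leave acetate, epoxide and enone intact.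

**Compound list**

1 | methyl 4-oxotetrahydrofuran-3-carboxylate | COC(=O)C1COCC1=O | starting material
2 | methyl 4-hydroxyfuran-3-carboxylate | COC(=O)c1cocc1O | intermediate
3 | methyl 4-(triisopropylsilyloxy)furan-3-carboxylate | COC(=O)c1cocc1O[Si](C(C)C)(C(C)C)C(C)C | intermediate
4 | [4-(triisopropylsilyloxy)furan-3-yl]methanol | OCc1cocc1O[Si](C(C)C)(C(C)C)C(C)C | intermediate
5 | geranyl bromide, (2E)-1-bromo-3,7-dimethylocta-2,6-diene | CC(C)=CCC/C(C)=C/CBr | starting material
6 | trimethyl[(5E)-6,10-dimethylundeca-5,9-dien-1-yn-1-yl]silane | CC(C)=CCC/C(C)=C/CCC#C[Si](C)(C)C | intermediate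
7 | (5E)-6,10-dimethylundeca-5,9-dien-1-yne | CC(C)=CCC/C(C)=C/CCC#C | intermediate
8 | dimethyl[(1E,5E)-2,6,10-trimethylundeca-1,5,9-trien-1-yl]alane (not isolated) | CC(C)=CCC/C(C)=C/CC/C(C)=C/[Al](C)C | intermediate
9 | (1E,5E)-1-iodo-2,6,10-trimethylundeca-1,5,9-triene | CC(C)=CCC/C(C)=C/CC/C(C)=C/I | intermediate
10 | 2-bromomalonaldehyde (2-bromopropanedial, reacts as its enol) | O=CC(Br)C=O | starting material
11 | chlorodiisopropyl{[4-(triisopropylsilyloxy)furan-3-yl]methoxy}silane (not isolated) | Cl[Si](C(C)C)(C(C)C)OCc1cocc1O[Si](C(C)C)(C(C)C)C(C)C | intermediate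
12 | (2Z)-2-bromo-3-[diisopropyl({[4-(triisopropylsilyloxy)furan-3-yl]methoxy})silyloxy]prop-2-enal | O=C/C(Br)=C/O[Si](C(C)C)(C(C)C)OCc1cocc1O[Si](C(C)C)(C(C)C)C(C)C | intermediate
13 | cycloadduct: 7-oxabicyclo[2.2.1]hept-5-ene with exo-formyl and endo-bromo on C4, endo oxygen on C3, triisopropylsilyloxy on C6, and C7H2–O–Si(i-Pr)2–O–C3 bridge | O=C[C@@]1(Br)[C@H]2O[C@@H]([C@@H]1O[Si](C(C)C)(C(C)C)OC3)C3=C2O[Si](C(C)C)(C(C)C)C(C)C | intermediate
14 | [(1E,5E)-2,6,10-trimethylundeca-1,5,9-trien-1-yl]lithium (not isolated) | CC(C)=CCC/C(C)=C/CC/C(C)=C/[Li] | intermediate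
15 | lithium alkoxide of the C1′-(S) carbinol from 13 and 14 (not isolated) | CC(C)=CCC/C(C)=C/CC/C(C)=C/[C@H](O[Li])[C@@]1(Br)[C@H]2O[C@@H]([C@@H]1O[Si](C(C)C)(C(C)C)OC3)C3=C2O[Si](C(C)C)(C(C)C)C(C)C | intermediate
16 | C1′-(S) tert-butyldimethylsilyl ether of the alkenyl adduct (ring as in 13, chain 2E,6E) | CC(C)=CCC/C(C)=C/CC/C(C)=C/[C@H](O[Si](C)(C)C(C)(C)C)[C@@]1(Br)[C@H]2O[C@@H]([C@@H]1O[Si](C(C)C)(C(C)C)OC3)C3=C2O[Si](C(C)C)(C(C)C)C(C)C | intermediate
17 | C6 enolate of the 7-oxanorbornan-2-one, silaketal intact (not isolated) | CC(C)=CCC/C(C)=C/CC/C(C)=C/[C@H](O[Si](C)(C)C(C)(C)C)[C@@]1(Br)[C@H]2O[C@@H]([C@@H]1O[Si](C(C)C)(C(C)C)OC3)C3=C2[O-] | intermediate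
18 | ring-opened cyclohexenone C5 alkoxide with C4–Br anti to C5–O, silaketal intact (not isolated) | [O-][C@H]1C(=O)C2=C[C@H](O[Si](C(C)C)(C(C)C)OC2)[C@@]1(Br)[C@@H](O[Si](C)(C)C(C)(C)C)/C=C(\C)CC/C=C(\C)CCC=C(C)C | intermediate
19 | (1R,5S,6R)-6-[(1S,2E,6E)-1-(tert-butyldimethylsilyloxy)-3,7,11-trimethyldodeca-2,6,10-trien-1-yl]-5-hydroxy-3-(hydroxymethyl)-7-oxabicyclo[4.1.0]hept-3-en-2-one | OCC1=C[C@H](O)[C@@]2([C@@H](O[Si](C)(C)C(C)(C)C)/C=C(\C)CC/C=C(\C)CCC=C(C)C)O[C@H]2C1=O | intermediate
20 | [(1R,5S,6R)-6-[(1S,2E,6E)-1-(tert-butyldimethylsilyloxy)-3,7,11-trimethyldodeca-2,6,10-trien-1-yl]-5-hydroxy-2-oxo-7-oxabicyclo[4.1.0]hept-3-en-3-yl]methyl acetate | CC(=O)OCC1=C[C@H](O)[C@@]2([C@@H](O[Si](C)(C)C(C)(C)C)/C=C(\C)CC/C=C(\C)CCC=C(C)C)O[C@H]2C1=O | intermediate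
21 | [(1R,5S,6R)-5-hydroxy-6-[(1S,2E,6E)-1-hydroxy-3,7,11-trimethyldodeca-2,6,10-trien-1-yl]-2-oxo-7-oxabicyclo[4.1.0]hept-3-en-3-yl]methyl acetate | CC(=O)OCC1=C[C@H](O)[C@@]2([C@@H](O)/C=C(\C)CC/C=C(\C)CCC=C(C)C)O[C@H]2C1=O | target

**Totals and risks**

Total step count: 12. Longest linear sequence: 9 steps (steps 1, 2, 3, 7, 8, 9, 10, 11, 12).

Steps most likely to fail:

Step 8. The tethered transition state may be too strained, a stepwise Mukaiyama–Michael attack of C5 on C3 may leak in, or facial selectivity may be poor. The fallback uses known reactions only, sets out from 10 (with 14 as made in step 9) and comes back at 19. The tether is given up, regiochemistry is left to a 3-alkylfuran, and the C6 oxygen is added afterwards. Furan-3-ylmethanol (OCc1ccoc1) with Et3SiCl and imidazole gives triethyl(furan-3-ylmethoxy)silane F1. Compound 10 with Et3SiCl and Et3N gives (2Z)-2-bromo-3-(triethylsilyloxy)prop-2-enal F2. Their intermolecular Diels–Alder reaction with the same oxazaborolidinone catalyst (known for furan and 2-bromoacrolein; the 3-alkyl group directs C2 to the enal β-carbon) should give the exo-formyl endo-bromo cycloadduct F3. Addition of 14 gives lithium alkoxide F4, and TBSOTf gives silyl ether F5. 9-BBN adds only to the strained ring alkene (boron on the less substituted C6, exo face) to give borane F6, and NaBO3 gives exo alcohol F7. Dess–Martin periodinane gives ketone F8. Bu4NF removes both triethylsilyl groups to the ketone diol F9, enolises it, and the bridge opens to the ring-opened bromohydrin F10, which closes to 19.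

Step 9. Facial selectivity at C1′ may be poor, or the lithium alkoxide may close onto C4–Br before it is silylated. The fallback sets out from 13 and comes back at 16, and replaces substrate control by reagent control. Compound 14 is added as before and the mixture of 15 and its C1′-epimeric lithium alkoxide F11 is quenched cold with NH4Cl to the bromohydrin epimer mixture F12. Dess–Martin periodinane gives the α-bromo dienone F13. Reduction with (R)-2-methyl-CBS-oxazaborolidine [(3aR)-1-methyl-3,3-diphenyltetrahydro-1H,3H-pyrrolo[1,2-c][1,3,2]oxazaborole] and catecholborane, with the quaternary C4 as the large group, should give the (S)-bromohydrin F14. TBSOTf and 2,6-lutidine then give 16.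

Step 10. The unbuffered fluoride may cause β-elimination of the C7 silanolate or dehydrobromination, and three free alkoxides may allow Payne-type migration of the epoxide. The fallback sets out from 16 and comes back at 19, and separates the base cascade from the cleavage of the silicon bridge. K2CO3 in MeOH at 0 °C cleaves only the enol silyl ether by methanolysis. The cascade then runs through 17 and 18 with C3–O and C7–O still tied to silicon and gives the silaketal-bridged epoxy enone F15. Et3N·3HF then removes the silicon bridge to give 19.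

**Further compounds**

F1 | step 8 | triethyl(furan-3-ylmethoxy)silane | CC[Si](CC)(CC)OCc1ccoc1
F2 | step 8 | (2Z)-2-bromo-3-(triethylsilyloxy)prop-2-enal | O=C/C(Br)=C/O[Si](CC)(CC)CC
F3 | step 8 | intermolecular cycloadduct: 7-oxabicyclo[2.2.1]hept-5-ene with exo-formyl and endo-bromo on C4, endo triethylsilyloxy on C3, triethylsilyloxymethyl on C1 | O=C[C@@]1(Br)[C@H]2O[C@@H]([C@@H]1O[Si](CC)(CC)CC)C(CO[Si](CC)(CC)CC)=C2
F4 | step 8 | lithium alkoxide from F3 and 14 | CC(C)=CCC/C(C)=C/CC/C(C)=C/[C@H](O[Li])[C@@]1(Br)[C@H]2O[C@@H]([C@@H]1O[Si](CC)(CC)CC)C(CO[Si](CC)(CC)CC)=C2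
F5 | step 8 | C1′-(S) tert-butyldimethylsilyl ether of the adduct of F3 and 14 | CC(C)=CCC/C(C)=C/CC/C(C)=C/[C@H](O[Si](C)(C)C(C)(C)C)[C@@]1(Br)[C@H]2O[C@@H]([C@@H]1O[Si](CC)(CC)CC)C(CO[Si](CC)(CC)CC)=C2
F6 | step 8 | C6 exo B-alkyl-9-borabicyclo[3.3.1]nonane from F5 | CC(C)=CCC/C(C)=C/CC/C(C)=C/[C@H](O[Si](C)(C)C(C)(C)C)[C@@]1(Br)[C@H]2O[C@@H]([C@@H]1O[Si](CC)(CC)CC)[C@@H](CO[Si](CC)(CC)CC)[C@@H]2B3C4CCCC3CCC4
F7 | step 8 | C6 exo alcohol from F6 | CC(C)=CCC/C(C)=C/CC/C(C)=C/[C@H](O[Si](C)(C)C(C)(C)C)[C@@]1(Br)[C@H]2O[C@@H]([C@@H]1O[Si](CC)(CC)CC)[C@@H](CO[Si](CC)(CC)CC)[C@@H]2O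
F8 | step 8 | 7-oxanorbornan-2-one (C6 ketone) from F7 | CC(C)=CCC/C(C)=C/CC/C(C)=C/[C@H](O[Si](C)(C)C(C)(C)C)[C@@]1(Br)[C@H]2O[C@@H]([C@@H]1O[Si](CC)(CC)CC)[C@@H](CO[Si](CC)(CC)CC)C2=O
F9 | step 8 | ketone diol from F8 after loss of both triethylsilyl groups | CC(C)=CCC/C(C)=C/CC/C(C)=C/[C@H](O[Si](C)(C)C(C)(C)C)[C@@]1(Br)[C@H]2O[C@@H]([C@@H]1O)[C@@H](CO)C2=O
F10 | step 8 | ring-opened bromohydrin from F9 | O[C@H]1C(=O)C(CO)=C[C@H](O)[C@@]1(Br)[C@@H](O[Si](C)(C)C(C)(C)C)/C=C(\C)CC/C=C(\C)CCC=C(C)C
F11 | step 9 | C1′-(R) epimer of lithium alkoxide 15 | CC(C)=CCC/C(C)=C/CC/C(C)=C/[C@@H](O[Li])[C@@]1(Br)[C@H]2O[C@@H]([C@@H]1O[Si](C(C)C)(C(C)C)OC3)C3=C2O[Si](C(C)C)(C(C)C)C(C)C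
F12 | step 9 | bromohydrin from 13 and 14 as C1′ epimer mixture | CC(C)=CCC/C(C)=C/CC/C(C)=C/C(O)[C@@]1(Br)[C@H]2O[C@@H]([C@@H]1O[Si](C(C)C)(C(C)C)OC3)C3=C2O[Si](C(C)C)(C(C)C)C(C)C
F13 | step 9 | α-bromo dienone (C1′ ketone) | CC(C)=CCC/C(C)=C/CC/C(C)=C/C(=O)[C@@]1(Br)[C@H]2O[C@@H]([C@@H]1O[Si](C(C)C)(C(C)C)OC3)C3=C2O[Si](C(C)C)(C(C)C)C(C)C
F14 | step 9 | C1′-(S) bromohydrin | CC(C)=CCC/C(C)=C/CC/C(C)=C/[C@H](O)[C@@]1(Br)[C@H]2O[C@@H]([C@@H]1O[Si](C(C)C)(C(C)C)OC3)C3=C2O[Si](C(C)C)(C(C)C)C(C)C
F15 | step 10 | silaketal-bridged epoxy enone (C7–O–Si(i-Pr)2–O–C3 kept, C1′-OTBS) | O=C1C2=C[C@H](O[Si](C(C)C)(C(C)C)OC2)[C@@]3([C@@H](O[Si](C)(C)C(C)(C)C)/C=C(\C)CC/C=C(\C)CCC=C(C)C)O[C@@H]13
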